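**Retrosynthetic overview**
1. 14 comes from dibenzyl ether 13 by neutral hydrogenolysis in the last step.
2. 13 comes from aryl lactone 9 and 2,2,4,4-tetramethylcyclobutane-1,3-dione 10. The CH2–C(=O) unit of the lactone is inserted into one C(=O)–C(CH3)2 bond of the four-membered ring, which builds the whole enol-trione carbocycle and frees the third phenol.
3. Enabling feature: the phenol oxygen on the arene carbon next to the one bearing the stereocentre can be tied to a trione carbonyl carbon as a six-membered dihydrocoumarin ring. The side-chain-bearing trione carbon is then an acidic lactone α-carbon, and its carbonyl neighbour is an aryl ester with a built-in phenoxide leaving group. The other four ring carbons, C(OH)–C(CH3)2–C(=O)–C(CH3)2, are the perimeter of dimethylketene dimer 10.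
4. 9 comes from 6 (Friedel–Crafts acylation), 6 from coumarin 4 (copper hydride asymmetric conjugate reduction sets the only stereocentre), and 4 from 1 + 2 (Pechmann condensation, then benzylation).
5. Ring order: arene (bought), pyranone ring (step 1, temporary), enol-trione ring (step 5, made from the four-membered ring while the lactone ring opens).

Key step: step 5

Assumption: (R)-DTBM-SEGPHOS is taken as the ligand antipode that sends hydride to the C4 face leading to (4S)-6. If the sense of induction is the opposite, the (S)-ligand is used and nothing else changes.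

**Step 1**
Reactants: 1 2-methylbenzene-1,3,5-triol; 2 ethyl 3-oxo-5-phenylpentanoate
Product: 3 5,7-dihydroxy-8-methyl-4-(2-phenylethyl)-2H-chromen-2-one
Conditions: CF3CO2H, 70 °C
Reagents that add atoms: none
Why: Pechmann condensation of a phloroglucinol with a β-keto ester is the standard entry to 4-alkyl-5,7-dihydroxycoumarins; closure through the hydroxyl next to the methyl group should be favoured because it keeps the crowded 4,5-peri region free of a buttressing 6-substituent, and the 6-methyl lactone isomer would lead to the same 14 anyway, since the lactone oxygen ends as a free phenol.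

**Step 2**
Reactants: 3 5,7-dihydroxy-8-methyl-4-(2-phenylethyl)-2H-chromen-2-one
Product: 4 5,7-bis(benzyloxy)-8-methyl-4-(2-phenylethyl)-2H-chromen-2-one
Conditions: BnBr (2.4 equiv), K2CO3 (3 equiv), DMF, 60 °C
Reagents that add atoms: benzyl bromide, BrCc1ccccc1
Why: Williamson ether synthesis on the two acidic coumarin phenols, with benzyl chosen because it withstands copper hydride, the acylating anhydride and amide bases and leaves at the end under neutral hydrogenolysis.

**Step 3**
Reactants: 4 5,7-bis(benzyloxy)-8-methyl-4-(2-phenylethyl)-2H-chromen-2-one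
Product: 6 (4S)-5,7-bis(benzyloxy)-8-methyl-4-(2-phenylethyl)-3,4-dihydro-2H-chromen-2-one, via boron enolate 5 (not isolated)
Conditions: CuCl (5 mol %), NaOt-Bu (10 mol %), (R)-DTBM-SEGPHOS (5.5 mol %), pinacolborane (1.5 equiv), toluene, rt; aq NH4Cl
Reagents that add atoms: pinacolborane, [H]B1OC(C)(C)C(C)(C)O1 (its boron, oxygen and carbon atoms stay only in 5; 6 keeps hydrogen alone)
Why: Copper hydride-catalysed asymmetric conjugate reduction (1,4-hydroboration) of 4-substituted coumarins is a known reaction class in which the ligand-bound monovalent copper hydride delivers hydride to one face of C4 of the geometrically fixed enoate, which sets the only stereocentre as S, while trapping as boron enolate 5 stops further reduction of the lactone.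

**Step 4**
Reactants: 6 (4S)-5,7-bis(benzyloxy)-8-methyl-4-(2-phenylethyl)-3,4-dihydro-2H-chromen-2-one; 7 3-phenylpropanoic acid
Product: 9 (4S)-5,7-bis(benzyloxy)-8-methyl-4-(2-phenylethyl)-6-(3-phenylpropanoyl)-3,4-dihydro-2H-chromen-2-one, via mixed anhydride 8 (not isolated)
Conditions: 7, (CF3CO)2O, CH2Cl2, 0 °C; then 6, 0 °C to rt
Reagents that add atoms: trifluoroacetic anhydride, O=C(OC(=O)C(F)(F)F)C(F)(F)F (its atoms stay only in 8; none in 9)
Why: Friedel–Crafts acylation by an acyl trifluoroacetate, as used for benzyl-protected phloroglucinols, should go to C6 because it is the only free ring position and lies ortho to both benzyloxy groups and para to the lactone oxygen, and the metal-free medium should spare the benzyl ethers, the lactone and the stereocentre.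

**Step 5**
Reactants: 9 (4S)-5,7-bis(benzyloxy)-8-methyl-4-(2-phenylethyl)-6-(3-phenylpropanoyl)-3,4-dihydro-2H-chromen-2-one; 10 2,2,4,4-tetramethylcyclobutane-1,3-dione
Product: 13 2-[(1R)-1-[4,6-bis(benzyloxy)-2-hydroxy-3-methyl-5-(3-phenylpropanoyl)phenyl]-3-phenylpropyl]-3-hydroxy-4,4,6,6-tetramethylcyclohex-2-ene-1,5-dione, via cyclobutanol aldol adduct 11 (not isolated), via acyl lactone 12 (not isolated)
Conditions: LiN(SiMe3)2 (1.0 equiv), THF, −78 to −40 °C; 10 (1.05 equiv), −78 to 0 °C; KN(SiMe3)2 (2.5 equiv), 0 °C to rt; 1 M HCl, 0 °C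
Reagents that add atoms: none
Why: Proposed new method: LiN(SiMe3)2 converts the lactone α-CH2 of 9 into its enolate, which adds to one carbonyl of the strained, non-enolisable dione 10 to give the alkoxide of 11; retro-Claisen cleavage of the neighbouring C(=O)–C(CH3)2 ring bond releases the ring strain, makes the first new C–C bond irreversible and leaves 12 as its isopropyl-ketone enolate, and this tertiary enolate, regenerated by KN(SiMe3)2 after the expected proton shift from the acidic C3–H, attacks the aryl lactone carbonyl (directly or after E1cB loss of the phenoxide to an acylketene), which forms the second C–C bond, closes the trione ring and frees the phenol. The closest known reaction types are the ring opening of 10 by organolithium, alkoxide and amine nucleophiles to 2,2,4-trimethyl-3-oxopentanoyl derivatives, the alkoxide-induced conversion of dimethylketene dimers into hexamethylcyclohexane-1,3,5-trione through the same kind of tertiary enolate, and the Dieckmann closure of 3,5-dioxo esters to syncarpic acids; the net two-carbon insertion of a lactone CH2–C(=O) unit into 10 has not been described. The only ring closed is the six-membered carbocycle, by a 6-(enolendo)-exo-trig acyl substitution (exo-dig if the ketene is the acceptor), while the four-membered ring and the lactone ring are both opened. No stereocentre is created in 13, because the transient centre at C3 of 11 and 12 is erased on enolisation and the benzylic centre is β to every enolate involved and bears no acidic hydrogen, so its configuration is retained and the descriptor changes from S to R only through the change of priorities. The step needs site selectivity in the first deprotonation, which is secured by the aryl-ester α-CH2 being several pK units more acidic than the α-CH2 of the twisted ketone flanked by two benzyloxy groups, by using one equivalent of base with time to equilibrate, and by adding the extra base only after 10 is consumed. C- versus O-acylation in the closure is under thermodynamic control, since an enol lactone from O-attack is reopened by the liberated phenoxide whereas the vinylogous-acid enolate of 13 is the sink.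

**Step 6**
Reactants: 13 2-[(1R)-1-[4,6-bis(benzyloxy)-2-hydroxy-3-methyl-5-(3-phenylpropanoyl)phenyl]-3-phenylpropyl]-3-hydroxy-4,4,6,6-tetramethylcyclohex-2-ene-1,5-dione
Product: 14 2-[(1R)-3-phenyl-1-[2,4,6-trihydroxy-3-methyl-5-(3-phenylpropanoyl)phenyl]propyl]-3-hydroxy-4,4,6,6-tetramethylcyclohex-2-ene-1,5-dione
Conditions: H2 (1 atm), Pd/C (10 wt %), EtOAc–MeOH, rt
Reagents that add atoms: none
Why: Catalytic hydrogenolysis of aryl benzyl ethers runs under neutral conditions that should leave the hydrogen-bonded aryl ketone, the tetrasubstituted enol and the stereocentre untouched and avoid the acid that would cyclodehydrate the enol onto a phenol.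

**Compound list**
1 | 2-methylbenzene-1,3,5-triol (2-methylphloroglucinol) | Cc1c(O)cc(O)cc1O | starting material
2 | ethyl 3-oxo-5-phenylpentanoate | CCOC(=O)CC(=O)CCc1ccccc1 | starting material
3 | 5,7-dihydroxy-8-methyl-4-(2-phenylethyl)-2H-chromen-2-one | O=C1C=C(CCc2ccccc2)c2c(O)cc(O)c(C)c2O1 | intermediate
4 | 5,7-bis(benzyloxy)-8-methyl-4-(2-phenylethyl)-2H-chromen-2-one | O=C1C=C(CCc2ccccc2)c2c(OCc3ccccc3)cc(OCc3ccccc3)c(C)c2O1 | intermediate
5 | (4S)-5,7-bis(benzyloxy)-8-methyl-4-(2-phenylethyl)-2-[(4,4,5,5-tetramethyl-1,3,2-dioxaborolan-2-yl)oxy]-4H-chromene (boron enolate, not isolated) | CC1(C)OB(OC2=C[C@H](CCc3ccccc3)c3c(OCc4ccccc4)cc(OCc4ccccc4)c(C)c3O2)OC1(C)C | intermediate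
6 | (4S)-5,7-bis(benzyloxy)-8-methyl-4-(2-phenylethyl)-3,4-dihydro-2H-chromen-2-one | O=C1C[C@H](CCc2ccccc2)c2c(OCc3ccccc3)cc(OCc3ccccc3)c(C)c2O1 | intermediate
7 | 3-phenylpropanoic acid | OC(=O)CCc1ccccc1 | starting material
8 | 3-phenylpropanoic trifluoroacetic anhydride (not isolated) | O=C(CCc1ccccc1)OC(=O)C(F)(F)F | intermediate
9 | (4S)-5,7-bis(benzyloxy)-8-methyl-4-(2-phenylethyl)-6-(3-phenylpropanoyl)-3,4-dihydro-2H-chromen-2-one | O=C1C[C@H](CCc2ccccc2)c2c(OCc3ccccc3)c(C(=O)CCc3ccccc3)c(OCc3ccccc3)c(C)c2O1 | intermediate
10 | 2,2,4,4-tetramethylcyclobutane-1,3-dione | CC1(C)C(=O)C(C)(C)C1=O | starting material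
11 | (4S)-5,7-bis(benzyloxy)-3-(1-hydroxy-2,2,4,4-tetramethyl-3-oxocyclobutyl)-8-methyl-4-(2-phenylethyl)-6-(3-phenylpropanoyl)-3,4-dihydro-2H-chromen-2-one (C3 left open, trans to the phenylethyl group expected; not isolated) | O=C1C(C2(O)C(C)(C)C(=O)C2(C)C)[C@H](CCc2ccccc2)c2c(OCc3ccccc3)c(C(=O)CCc3ccccc3)c(OCc3ccccc3)c(C)c2O1 | intermediate
12 | (4S)-5,7-bis(benzyloxy)-8-methyl-4-(2-phenylethyl)-6-(3-phenylpropanoyl)-3-(2,2,4-trimethyl-3-oxopentanoyl)-3,4-dihydro-2H-chromen-2-one (C3 left open, enolisable; not isolated) | O=C1C(C(=O)C(C)(C)C(=O)C(C)C)[C@H](CCc2ccccc2)c2c(OCc3ccccc3)c(C(=O)CCc3ccccc3)c(OCc3ccccc3)c(C)c2O1 | intermediate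
13 | 2-[(1R)-1-[4,6-bis(benzyloxy)-2-hydroxy-3-methyl-5-(3-phenylpropanoyl)phenyl]-3-phenylpropyl]-3-hydroxy-4,4,6,6-tetramethylcyclohex-2-ene-1,5-dione | Cc1c(OCc2ccccc2)c(C(=O)CCc2ccccc2)c(OCc2ccccc2)c([C@@H](CCc2ccccc2)C2=C(O)C(C)(C)C(=O)C(C)(C)C2=O)c1O | intermediate
14 | 2-[(1R)-3-phenyl-1-[2,4,6-trihydroxy-3-methyl-5-(3-phenylpropanoyl)phenyl]propyl]-3-hydroxy-4,4,6,6-tetramethylcyclohex-2-ene-1,5-dione (CNP0236721.1) | Cc1c(O)c(C(=O)CCc2ccccc2)c(O)c([C@@H](CCc2ccccc2)C2=C(O)C(C)(C)C(=O)C(C)(C)C2=O)c1O | target

Total step count: 6
Longest linear sequence: 6 steps (from 1 or 2 to 14)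

**Steps most likely to fail**

1. **Step 5.**
   - What may go wrong: slow addition of the hindered enolate to the flanked cyclobutanedione carbonyl; stalling after the first bond at the stabilised acyl lactone enolate; competing enolisation and acylation at the aryl ketone.
   - Fallback (known chemistry of this natural product family): it sets out from 1 and 7 and comes back at 14. Friedel–Crafts acylation of 1 with 7 in BF3·OEt2 gives 1-(2,4,6-trihydroxy-3-methylphenyl)-3-phenylpropan-1-one F1. Commercial syncarpic acid (2,2,4,4-tetramethylcyclohexane-1,3,5-trione) and 3-phenylpropanal undergo Knoevenagel condensation to 2,2,4,4-tetramethyl-6-(3-phenylpropylidene)cyclohexane-1,3,5-trione F2. The only free arene carbon of F1 is then added to F2 in an enantioselective Friedel–Crafts-type Michael addition under a chiral lithium aluminium bis(binaphthoxide) complex, LiAl(BINOLate)2, of the antipode that gives the R centre. This leads directly to 14.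

2. **Step 3.**
   - What may go wrong: low turnover on the electron-rich, peri-crowded coumarin; poor facial selectivity; further reduction of the lactone carbonyl.
   - Fallback: it sets out from 4 and comes back at 6, replacing hydride conjugate addition by carboxylate-directed asymmetric hydrogenation of the opened ring. NaOH in MeOH opens the lactone to (2Z)-3-[4,6-bis(benzyloxy)-2-hydroxy-3-methylphenyl]-5-phenylpent-2-enoic acid F3, handled as its disodium salt. Homogeneous hydrogenation with [Rh(cod)Cl]2 and a Chiraphos antipode spares the benzyl ethers and gives (3S)-3-[4,6-bis(benzyloxy)-2-hydroxy-3-methylphenyl]-5-phenylpentanoic acid F4. This relactonises to 6 on acidification.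

3. **Step 4.**
   - What may go wrong: acidolytic loss or migration of a benzyl group; sluggish substitution at the position flanked by two benzyloxy groups.
   - Fallback: it sets out from 6 and comes back at 9, doing the acylation on free phenols. Hydrogenolysis (H2, Pd/C) gives (4S)-5,7-dihydroxy-8-methyl-4-(2-phenylethyl)-3,4-dihydro-2H-chromen-2-one F5. Classical phloroglucinol acylation with 7 in BF3·OEt2 at 60 °C gives (4S)-5,7-dihydroxy-8-methyl-4-(2-phenylethyl)-6-(3-phenylpropanoyl)-3,4-dihydro-2H-chromen-2-one F6. Benzylation (BnBr, K2CO3, DMF) returns 9. A shift of the lactone to the other ortho oxygen at the free-phenol stage would be harmless, because both lactones lead to 14.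

**Further compounds**
F1 | step 5 | 1-(2,4,6-trihydroxy-3-methylphenyl)-3-phenylpropan-1-one | Cc1c(O)cc(O)c(C(=O)CCc2ccccc2)c1O
F2 | step 5 | 2,2,4,4-tetramethyl-6-(3-phenylpropylidene)cyclohexane-1,3,5-trione | CC1(C)C(=O)C(=CCCc2ccccc2)C(=O)C(C)(C)C1=O
F3 | step 3 | (2Z)-3-[4,6-bis(benzyloxy)-2-hydroxy-3-methylphenyl]-5-phenylpent-2-enoic acid | OC(=O)/C=C(/CCc1ccccc1)c1c(O)c(C)c(OCc2ccccc2)cc1OCc1ccccc1
F4 | step 3 | (3S)-3-[4,6-bis(benzyloxy)-2-hydroxy-3-methylphenyl]-5-phenylpentanoic acid | OC(=O)C[C@H](CCc1ccccc1)c1c(O)c(C)c(OCc2ccccc2)cc1OCc1ccccc1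
F5 | step 4 | (4S)-5,7-dihydroxy-8-methyl-4-(2-phenylethyl)-3,4-dihydro-2H-chromen-2-one | O=C1C[C@H](CCc2ccccc2)c2c(O)cc(O)c(C)c2O1
F6 | step 4 | (4S)-5,7-dihydroxy-8-methyl-4-(2-phenylethyl)-6-(3-phenylpropanoyl)-3,4-dihydro-2H-chromen-2-one | O=C1C[C@H](CCc2ccccc2)c2c(O)c(C(=O)CCc3ccccc3)c(O)c(C)c2O1
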